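The ten-membered carbocycle (C1–C10) is disconnected across C5–C10 to a trans-fused eudesmane (rings A and B): C5 and C10 lie opposite one another in that ring, and each epoxide (C1/C10, C4/C5) is the oxide of an E alkene, so a single C5–C10 bond conceals both. Hydroboration of the tetrasubstituted C4=C5 bond of a 1β-mesyloxyeudesm-4-ene, then methoxide, severs that bond in a Grob-type fragmentation; one operation delivers both E alkenes and the germacrane ring with C6 and C8 intact. The precursor, reached from (−)-α-santonin (1), carries the complete 13-silyloxy butenolide (ring C), a silyl-protected 8α-hydroxyl and an equatorial 1β-mesylate.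

Key step: step 14

Remark: eudesmane/germacrane numbering is used (ring A: C1–C5 and C10; ring B: C5–C10; ring C: the lactone with C11–C13); α is the face opposite the C10 methyl; the target SMILES is read as the (1R,4R,5R,6S,8S,10R) isomer; step 1 assumes that the fungal 8α-hydroxylation of santonin can be run on preparative scale.

Step 1
Reactants: 1 (−)-α-santonin
Product: 2 (−)-artemisin (8α-hydroxy-3-oxoeudesma-1,4-dien-12,6α-olide)
Conditions: Aspergillus niger (growing whole cells), air, glucose–peptone broth, 28 °C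
Reagents that add atoms: dioxygen, O=O
Why: Whole-cell cytochrome P450 hydroxylation of the unactivated ring-B methylene is a known fungal biotransformation of santonin that replaces the equatorial 8α hydrogen by hydroxyl with retention (C8 becomes S), an oxidation that no chemical reagent would direct to C8 once the other functionality is in place.

Step 2
Reactants: 2 (−)-artemisin
Product: 3 8α-triethylsilyloxy-3-oxoeudesma-1,4-dien-12,6α-olide
Conditions: Et3SiCl, imidazole, DMF, 0 °C → rt
Reagents that add atoms: chlorotriethylsilane, CC[Si](Cl)(CC)CC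
Why: Silyl ether formation on the equatorial secondary hydroxyl; the triethylsilyl group keeps O8 from attacking the lactone carbonyl (12,8-olide formation), from being oxidised in step 6 and from binding borane in step 14, and can later be removed beside the C13 silyl ether.

Step 3
Reactants: 3 8α-triethylsilyloxy-3-oxoeudesma-1,4-dien-12,6α-olide
Product: 4 1α,2α-epoxy-3-oxo-8α-triethylsilyloxyeudesm-4-en-12,6α-olide
Conditions: t-BuOOH, BnMe3N+ OH− (cat.), THF, 0 °C → rt
Reagents that add atoms: tert-butyl hydroperoxide, CC(C)(C)OO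
Why: Weitz–Scheffer nucleophilic epoxidation: tert-butyl peroxide anion adds to C1 of the less substituted enone arm from the α face, opposite the C10 methyl, and the enolate closes onto oxygen, so C1 and C2 are set as the 1α,2α-epoxide while the tetrasubstituted C4=C5 arm, the lactone and the silyl ether remain.

Step 4
Reactants: 4 1α,2α-epoxy-3-oxo-8α-triethylsilyloxyeudesm-4-en-12,6α-olide
Product: 6 1α-hydroxy-8α-triethylsilyloxyeudesma-2,4-dien-12,6α-olide, via epoxy hydrazone 5 (not isolated)
Conditions: N2H4·H2O, AcOH, MeOH, 0 °C → rt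
Reagents that add atoms: none
Why: Wharton transposition: the C3 hydrazone opens the epoxide to a vinyldiazene that loses N2, which deletes the C3 oxygen and moves the unsaturation to C2=C3 beside the untouched C4=C5 bond, and since the C1–O bond is never broken the carbinol keeps the 1α (axial) configuration of the epoxide.

Step 5
Reactants: 6 1α-hydroxy-8α-triethylsilyloxyeudesma-2,4-dien-12,6α-olide
Product: 7 1α-hydroxy-8α-triethylsilyloxyeudesm-4-en-12,6α-olide
Conditions: 2-O2NC6H4SO2NHNH2, Et3N, CH2Cl2, rt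
Reagents that add atoms: none
Why: Diimide reduction: concerted syn delivery of two hydrogens saturates the cis-disubstituted C2=C3 bond, whereas the tetrasubstituted C4=C5 bond is inert to diimide and cannot migrate, and no stereocentre is formed.

Step 6
Reactants: 7 1α-hydroxy-8α-triethylsilyloxyeudesm-4-en-12,6α-olide
Product: 8 1-oxo-8α-triethylsilyloxyeudesm-4-en-12,6α-olide
Conditions: (n-Pr4N)RuO4 (5 mol%), N-methylmorpholine N-oxide, 4 Å MS, CH2Cl2, rt
Reagents that add atoms: none
Why: Ley–Griffith oxidation of the hindered axial carbinol to the C1 ketone removes the wrongly configured centre under neutral conditions that spare the silyl ether, the lactone and C4=C5 (the ketone cannot conjugate with it because C10 is quaternary).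

Step 7
Reactants: 8 1-oxo-8α-triethylsilyloxyeudesm-4-en-12,6α-olide
Product: 9 1β-hydroxy-8α-triethylsilyloxyeudesm-4-en-12,6α-olide
Conditions: NaBH4, MeOH, −20 → 0 °C
Reagents that add atoms: none
Why: Borohydride reduction: hydride approaches the C1 carbonyl from the α face, anti to the vicinal angular methyl, as in 10-methyl-1-decalones, so the new C1 centre is the equatorial 1β-alcohol required for the fragmentation, and the lactone is not reduced at this temperature.

Step 8
Reactants: 9 1β-hydroxy-8α-triethylsilyloxyeudesm-4-en-12,6α-olide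
Product: 12 1β-hydroxy-8α-triethylsilyloxyeudesma-4,11(13)-dien-12,6α-olide, via 11β-phenylselenide 10 (not isolated), via selenoxide 11 (not isolated)
Conditions: LiN(i-Pr)2 (2.2 equiv), THF, −78 °C; PhSeCl; then AcOH, 30% H2O2, pyridine, 0 °C → rt
Reagents that add atoms: none
Why: Selenoxide syn-elimination: the lithium enolate of the trans-fused lactone is selenenylated at C11 from the β face, anti to C7–H, so the derived selenoxide finds syn hydrogens only on C13 and gives the exocyclic 11(13)-alkene; C11 ceases to be a stereocentre and buffering with pyridine limits epoxidation of C4=C5 by selenium peracids.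

Step 9
Reactants: 12 1β-hydroxy-8α-triethylsilyloxyeudesma-4,11(13)-dien-12,6α-olide
Product: 13 1β,11-dihydroxy-8α-triethylsilyloxy-13-noreudesma-4,7(11)-dien-12,6α-olide (enol of the 11-oxo lactone)
Conditions: OsO4 (2 mol%), NaIO4, 2,6-lutidine, dioxane/H2O, rt
Reagents that add atoms: sodium periodate (oxygen source, relayed by OsO4), [Na+].[O-]I(=O)(=O)=O
Why: Lemieux–Johnson cleavage: OsO4 dihydroxylates the exposed 1,1-disubstituted alkene far faster than the shielded tetrasubstituted C4=C5 bond, periodate excises C13 as formaldehyde, and the α-keto lactone enolises toward its only α-hydrogen (H7), which fixes the ring-C double bond at C7=C11 with no regiochemical alternative (C7 thereby loses its stereocentre, as in the target).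

Step 10
Reactants: 13 1β,11-dihydroxy-8α-triethylsilyloxy-13-noreudesma-4,7(11)-dien-12,6α-olide
Product: 14 1β-hydroxy-8α-triethylsilyloxy-11-trifluoromethanesulfonyloxy-13-noreudesma-4,7(11)-dien-12,6α-olide
Conditions: PhNTf2, Et3N, CH2Cl2, 0 °C → rt
Reagents that add atoms: N-phenylbis(trifluoromethanesulfonimide), O=S(=O)(N(c1ccccc1)S(=O)(=O)C(F)(F)F)C(F)(F)F
Why: O-Sulfonylation of the acidic enol (enol triflate formation) with the mild triflyl donor PhNTf2, which leaves the neutral, hindered 1β-hydroxyl untouched, turns C11 into a cross-coupling site.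

Step 11
Reactants: 14 1β-hydroxy-8α-triethylsilyloxy-11-trifluoromethanesulfonyloxy-13-noreudesma-4,7(11)-dien-12,6α-olide
Product: 15 1β,13-dihydroxy-8α-triethylsilyloxyeudesma-4,7(11)-dien-12,6α-olide
Conditions: Bu3SnCH2OH, Pd(PPh3)4 (5 mol%), LiCl, dioxane, 90 °C
Reagents that add atoms: (tributylstannyl)methanol, OC[Sn](CCCC)(CCCC)CCCC
Why: Stille coupling: oxidative addition of the electron-poor vinyl triflate, chloride-assisted transfer of the hydroxymethyl group from tin and reductive elimination put C13 back on C11 as CH2OH, giving the tetrasubstituted butenolide without touching any stereocentre.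

Step 12
Reactants: 15 1β,13-dihydroxy-8α-triethylsilyloxyeudesma-4,7(11)-dien-12,6α-olide
Product: 16 13-(tert-butyldimethylsilyloxy)-1β-hydroxy-8α-triethylsilyloxyeudesma-4,7(11)-dien-12,6α-olide
Conditions: t-BuMe2SiCl (1.1 equiv), imidazole, CH2Cl2, 0 °C
Reagents that add atoms: tert-butyldimethylsilyl chloride, CC(C)(C)[Si](C)(C)Cl
Why: Silyl ether formation: the unhindered primary allylic hydroxyl reacts far faster with the bulky chlorosilane than the 1β-hydroxyl next to the quaternary C10, so one equivalent of reagent protects O13 selectively.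

Step 13
Reactants: 16 13-(tert-butyldimethylsilyloxy)-1β-hydroxy-8α-triethylsilyloxyeudesma-4,7(11)-dien-12,6α-olide
Product: 17 13-(tert-butyldimethylsilyloxy)-1β-methanesulfonyloxy-8α-triethylsilyloxyeudesma-4,7(11)-dien-12,6α-olide
Conditions: MeSO2Cl, Et3N, CH2Cl2, 0 °C
Reagents that add atoms: methanesulfonyl chloride, CS(=O)(=O)Cl
Why: Sulfonylation through sulfene converts even the hindered secondary 1β-hydroxyl into its mesylate with retention at C1, placing an equatorial leaving group antiperiplanar to the C5–C10 bond, and is left to the last step before the fragmentation so that the sulfonate meets no strong base.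

Step 14
Reactants: 17 13-(tert-butyldimethylsilyloxy)-1β-methanesulfonyloxy-8α-triethylsilyloxyeudesma-4,7(11)-dien-12,6α-olide
Product: 20 (1(10)E,4E)-13-(tert-butyldimethylsilyloxy)-8α-triethylsilyloxygermacra-1(10),4,7(11)-trien-12,6α-olide, via 4α-alkylborane 18 (not isolated), via sodium trimethoxyborate 19 (not isolated)
Conditions: BH3·THF (3 equiv), THF, 0 °C → rt; then NaOMe (3 equiv), MeOH, 0 °C
Reagents that add atoms: none
Why: BH3 adds syn to the C4=C5 bond from the α face, anti to the C10 methyl, with boron on the less encumbered C4 (C5 is flanked by the quaternary C10 and the oxygenated C6), giving a trans-decalin with an equatorial 4α-boryl group and 5α-H. Methoxide then turns the borane into a borate, and the antiperiplanar C4–B, C5–C10 and C1–O bonds break in a concerted Grob-type 1,4-fragmentation that expels mesylate and trimethyl borate. The closest known reaction is the boronate fragmentation of hydroborated octalin mesylates to cyclodeca-1,5-dienes. No ring is closed by bond formation, so no cyclisation mode applies: the ten-membered ring is the periphery of rings A and B and appears when their shared bond is cut. No stereocentre is created; the equatorial boron and mesylate translate into E geometry at both new alkenes, and C6 and C8 are carried over unchanged. The step needs regio- and face-selective hydroboration ahead of any attack on the conjugated lactone, which the electron-rich tetrasubstituted alkene, the absence of free hydroxyls and a methoxide charge kept at or below the total boron (a methoxyborate buffer that spares the γ-hydrogen at C6 and the lactone) are meant to secure.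

Step 15
Reactants: 20 (1(10)E,4E)-13-(tert-butyldimethylsilyloxy)-8α-triethylsilyloxygermacra-1(10),4,7(11)-trien-12,6α-olide
Product: 21 (1(10)E,4E)-13-(tert-butyldimethylsilyloxy)-8α-hydroxygermacra-1(10),4,7(11)-trien-12,6α-olide
Conditions: HF·pyridine, pyridine, THF, 0 °C
Reagents that add atoms: none
Why: Fluoride-mediated desilylation: buffered HF·pyridine cleaves the secondary triethylsilyl ether much faster than the primary tert-butyldimethylsilyl ether, and the buffered medium avoids acid-induced transannular cyclisation of the 1(10),4-diene and leaves C8 untouched.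

Step 16
Reactants: 21 (1(10)E,4E)-13-(tert-butyldimethylsilyloxy)-8α-hydroxygermacra-1(10),4,7(11)-trien-12,6α-olide, 22 tiglic acid
Product: 24 (1(10)E,4E)-13-(tert-butyldimethylsilyloxy)-8α-tigloyloxygermacra-1(10),4,7(11)-trien-12,6α-olide, via tiglic 2,4,6-trichlorobenzoic anhydride 23 (not isolated)
Conditions: 2,4,6-Cl3C6H2COCl, Et3N, toluene, rt; then 21, DMAP, rt
Reagents that add atoms: none
Why: Yamaguchi esterification: the mixed anhydride is attacked by DMAP at the less hindered tigloyl carbonyl and the acylpyridinium acylates the secondary allylic 8α-hydroxyl with retention at C8, without E/Z isomerisation of the tiglate and faster than O8 can attack the lactone carbonyl, O13 being silylated.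

Step 17
Reactants: 24 (1(10)E,4E)-13-(tert-butyldimethylsilyloxy)-8α-tigloyloxygermacra-1(10),4,7(11)-trien-12,6α-olide
Product: 25 (1R,10R,4R,5R)-13-(tert-butyldimethylsilyloxy)-1,10:4,5-diepoxy-8α-tigloyloxygermacr-7(11)-en-12,6α-olide
Conditions: dimethyldioxirane (2.3 equiv), acetone/CH2Cl2, −20 → 0 °C
Reagents that add atoms: dimethyldioxirane, CC1(C)OO1
Why: Dioxirane epoxidation: the two electron-rich trisubstituted ring alkenes react far faster than the conjugated butenolide and tiglate alkenes, and oxygen is delivered to the outer face of each alkene in the crossed ring conformation (both methyls on one side), the face formerly occupied by boron and by the mesylate, which converts each E alkene into a trans epoxide and sets C1, C10, C4 and C5 as R under neutral conditions.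

Step 18
Reactants: 25 (1R,10R,4R,5R)-13-(tert-butyldimethylsilyloxy)-1,10:4,5-diepoxy-8α-tigloyloxygermacr-7(11)-en-12,6α-olide
Product: 26 (1R,10R,4R,5R)-1,10:4,5-diepoxy-13-hydroxy-8α-tigloyloxygermacr-7(11)-en-12,6α-olide (CNP0111480.1)
Conditions: HF·pyridine, pyridine, THF, 0 °C → rt
Reagents that add atoms: none
Why: Fluoride-mediated desilylation of the primary C13 silyl ether under pyridine buffering should leave both epoxides, the lactone and the tiglate intact and cannot move the acyl group because no alkoxide is formed.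

Compound list
1 | (−)-α-santonin (3-oxoeudesma-1,4-dien-12,6α-olide, 11S) | C[C@H]1[C@@H]2CC[C@]3(C=CC(=O)C(=C3[C@H]2OC1=O)C)C | starting material
2 | (−)-artemisin (8α-hydroxy-3-oxoeudesma-1,4-dien-12,6α-olide) | C[C@H]1[C@@H]2[C@@H](O)C[C@]3(C=CC(=O)C(=C3[C@H]2OC1=O)C)C | intermediate
3 | 8α-triethylsilyloxy-3-oxoeudesma-1,4-dien-12,6α-olide | C[C@H]1[C@@H]2[C@@H](O[Si](CC)(CC)CC)C[C@]3(C=CC(=O)C(=C3[C@H]2OC1=O)C)C | intermediate
4 | 1α,2α-epoxy-3-oxo-8α-triethylsilyloxyeudesm-4-en-12,6α-olide | C[C@H]1[C@@H]2[C@@H](O[Si](CC)(CC)CC)C[C@]3([C@H]4O[C@H]4C(=O)C(=C3[C@H]2OC1=O)C)C | intermediate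
5 | C3 hydrazone of 4 (1α,2α-epoxy-3-hydrazono-8α-triethylsilyloxyeudesm-4-en-12,6α-olide) | C[C@H]1[C@@H]2[C@@H](O[Si](CC)(CC)CC)C[C@]3([C@H]4O[C@H]4C(=NN)C(=C3[C@H]2OC1=O)C)C | intermediate (not isolated)
6 | 1α-hydroxy-8α-triethylsilyloxyeudesma-2,4-dien-12,6α-olide | C[C@H]1[C@@H]2[C@@H](O[Si](CC)(CC)CC)C[C@]3([C@@H](O)C=CC(=C3[C@H]2OC1=O)C)C | intermediate
7 | 1α-hydroxy-8α-triethylsilyloxyeudesm-4-en-12,6α-olide | C[C@H]1[C@@H]2[C@@H](O[Si](CC)(CC)CC)C[C@]3([C@@H](O)CCC(=C3[C@H]2OC1=O)C)C | intermediate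
8 | 1-oxo-8α-triethylsilyloxyeudesm-4-en-12,6α-olide | C[C@H]1[C@@H]2[C@@H](O[Si](CC)(CC)CC)C[C@]3(C(=O)CCC(=C3[C@H]2OC1=O)C)C | intermediate
9 | 1β-hydroxy-8α-triethylsilyloxyeudesm-4-en-12,6α-olide | C[C@H]1[C@@H]2[C@@H](O[Si](CC)(CC)CC)C[C@]3([C@H](O)CCC(=C3[C@H]2OC1=O)C)C | intermediate
10 | 1β-hydroxy-11β-phenylseleno-8α-triethylsilyloxyeudesm-4-en-12,6α-olide (11α-methyl) | C[C@@]1([Se]c5ccccc5)[C@@H]2[C@@H](O[Si](CC)(CC)CC)C[C@]3([C@H](O)CCC(=C3[C@H]2OC1=O)C)C | intermediate (not isolated)
11 | selenoxide of 10 | C[C@@]1([Se](=O)c5ccccc5)[C@@H]2[C@@H](O[Si](CC)(CC)CC)C[C@]3([C@H](O)CCC(=C3[C@H]2OC1=O)C)C | intermediate (not isolated)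
12 | 1β-hydroxy-8α-triethylsilyloxyeudesma-4,11(13)-dien-12,6α-olide | C=C1[C@@H]2[C@@H](O[Si](CC)(CC)CC)C[C@]3([C@H](O)CCC(=C3[C@H]2OC1=O)C)C | intermediate
13 | 1β,11-dihydroxy-8α-triethylsilyloxy-13-noreudesma-4,7(11)-dien-12,6α-olide (enol of the 11-oxo lactone) | CC[Si](CC)(CC)O[C@H]1C[C@@]2(C)[C@H](O)CCC(C)=C2[C@H]2OC(=O)C(O)=C12 | intermediate
14 | 1β-hydroxy-8α-triethylsilyloxy-11-trifluoromethanesulfonyloxy-13-noreudesma-4,7(11)-dien-12,6α-olide | CC[Si](CC)(CC)O[C@H]1C[C@@]2(C)[C@H](O)CCC(C)=C2[C@H]2OC(=O)C(OS(=O)(=O)C(F)(F)F)=C12 | intermediate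
15 | 1β,13-dihydroxy-8α-triethylsilyloxyeudesma-4,7(11)-dien-12,6α-olide | CC[Si](CC)(CC)O[C@H]1C[C@@]2(C)[C@H](O)CCC(C)=C2[C@H]2OC(=O)C(CO)=C12 | intermediate
16 | 13-(tert-butyldimethylsilyloxy)-1β-hydroxy-8α-triethylsilyloxyeudesma-4,7(11)-dien-12,6α-olide | CC[Si](CC)(CC)O[C@H]1C[C@@]2(C)[C@H](O)CCC(C)=C2[C@H]2OC(=O)C(CO[Si](C)(C)C(C)(C)C)=C12 | intermediate
17 | 13-(tert-butyldimethylsilyloxy)-1β-methanesulfonyloxy-8α-triethylsilyloxyeudesma-4,7(11)-dien-12,6α-olide (key-step precursor) | CC[Si](CC)(CC)O[C@H]1C[C@@]2(C)[C@H](OS(C)(=O)=O)CCC(C)=C2[C@H]2OC(=O)C(CO[Si](C)(C)C(C)(C)C)=C12 | intermediate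
18 | 4α-boryl-4β-methyl-5αH adduct of 17 (4α-BH2 alkylborane, trans-decalin) | CC[Si](CC)(CC)O[C@H]1C[C@@]2(C)[C@H](OS(C)(=O)=O)CC[C@@](C)(B)[C@@H]2[C@H]2OC(=O)C(CO[Si](C)(C)C(C)(C)C)=C12 | intermediate (not isolated)
19 | sodium trimethoxyborate of 18 (B(OMe)3 anion on C4α) | CC[Si](CC)(CC)O[C@H]1C[C@@]2(C)[C@H](OS(C)(=O)=O)CC[C@@](C)([B-](OC)(OC)OC)[C@@H]2[C@H]2OC(=O)C(CO[Si](C)(C)C(C)(C)C)=C12.[Na+] | intermediate (not isolated)
20 | (1(10)E,4E)-13-(tert-butyldimethylsilyloxy)-8α-triethylsilyloxygermacra-1(10),4,7(11)-trien-12,6α-olide (key-step product) | CC[Si](CC)(CC)O[C@H]1C/C(C)=C/CC/C(C)=C/[C@H]2OC(=O)C(CO[Si](C)(C)C(C)(C)C)=C12 | intermediate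
21 | (1(10)E,4E)-13-(tert-butyldimethylsilyloxy)-8α-hydroxygermacra-1(10),4,7(11)-trien-12,6α-olide | O[C@H]1C/C(C)=C/CC/C(C)=C/[C@H]2OC(=O)C(CO[Si](C)(C)C(C)(C)C)=C12 | intermediate
22 | tiglic acid ((E)-2-methylbut-2-enoic acid) | C/C=C(\C)C(=O)O | starting material
23 | tiglic 2,4,6-trichlorobenzoic anhydride | C/C=C(\C)C(=O)OC(=O)c1c(Cl)cc(Cl)cc1Cl | intermediate (not isolated)
24 | (1(10)E,4E)-13-(tert-butyldimethylsilyloxy)-8α-tigloyloxygermacra-1(10),4,7(11)-trien-12,6α-olide | C/C=C(\C)C(=O)O[C@H]1C/C(C)=C/CC/C(C)=C/[C@H]2OC(=O)C(CO[Si](C)(C)C(C)(C)C)=C12 | intermediate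
25 | (1R,10R,4R,5R)-13-(tert-butyldimethylsilyloxy)-1,10:4,5-diepoxy-8α-tigloyloxygermacr-7(11)-en-12,6α-olide | C/C=C(\C)C(=O)O[C@H]1C[C@@]2(C)O[C@@H]2CC[C@@]2(C)O[C@@H]2[C@H]2OC(=O)C(CO[Si](C)(C)C(C)(C)C)=C12 | intermediate
26 | (1R,10R,4R,5R,6S,8S)-1,10:4,5-diepoxy-13-hydroxy-8α-tigloyloxygermacr-7(11)-en-12,6α-olide (CNP0111480.1) | C/C=C(\C)C(=O)O[C@H]1C[C@@]2(C)O[C@@H]2CC[C@@]2(C)O[C@@H]2[C@H]2OC(=O)C(CO)=C12 | target

Total step count: 18. Longest linear sequence: 18 steps (1 to 26; tiglic acid 22 enters at step 16).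

Steps most likely to fail

1. Step 14, the hydroboration–fragmentation. What may go wrong: the borane may be consumed by reduction of the conjugated lactone; boron may be delivered to C5 under the inductive pull of the allylic C6 oxygen, after which β-elimination opens the lactone; or the γ-hydrogen at C6 may exchange in the basic second stage with loss of configuration. Fallback: move the fragmentation ahead of the butenolide, so that the borane meets only a saturated lactone without an acidic γ-hydrogen. It sets out from 9. Mesylation (MeSO2Cl, Et3N) gives 1β-methanesulfonyloxy-8α-triethylsilyloxyeudesm-4-en-12,6α-olide F1. BH3·THF, then NaOMe in MeOH, gives (1(10)E,4E)-8α-triethylsilyloxygermacra-1(10),4-dien-12,6α-olide F2. Dimethyldioxirane gives (1R,10R,4R,5R)-1,10:4,5-diepoxy-8α-triethylsilyloxygermacran-12,6α-olide F3. The operations of step 8 give 1,10:4,5-diepoxy-8α-triethylsilyloxygermacr-11(13)-en-12,6α-olide F4. OsO4/NaIO4, now with no other alkene present, gives 1,10:4,5-diepoxy-11-hydroxy-8α-triethylsilyloxy-13-norgermacr-7(11)-en-12,6α-olide F5. PhNTf2/Et3N gives the 11-O-triflate of the diepoxide F6. Bu3SnCH2OH with Pd(PPh3)4 gives 1,10:4,5-diepoxy-13-hydroxy-8α-triethylsilyloxygermacr-7(11)-en-12,6α-olide F7. t-BuMe2SiCl/imidazole gives the 13-tert-butyldimethylsilyl ether of the diepoxide F8. HF·pyridine/pyridine gives 13-(tert-butyldimethylsilyloxy)-1,10:4,5-diepoxy-8α-hydroxygermacr-7(11)-en-12,6α-olide F9. Yamaguchi esterification with 22 comes back to the route at 25.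

2. Step 11, the hydroxymethyl Stille coupling. What may go wrong: slow transfer of the oxygen-bearing sp3 carbon from tin to the hindered vinylpalladium intermediate, so that reduction of the triflate or butyl transfer takes over. Fallback: bring C13 in as carbon monoxide. It sets out from 14: carbonylative reduction (Pd(PPh3)4, CO 1 atm, Bu3SnH, THF, 50 °C) gives 1β-hydroxy-13-oxo-8α-triethylsilyloxyeudesma-4,7(11)-dien-12,6α-olide F10, and Luche reduction of the aldehyde (NaBH4, CeCl3·7H2O, MeOH, −40 °C) comes back to the route at 15.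

3. Step 17, the double epoxidation. What may go wrong: poor facial selectivity if the ten-membered ring reacts through a conformer that turns the inner face of an alkene outward, and over-oxidation at the tiglate. Fallback: reagent control in place of substrate control. It sets out from 24: Shi epoxidation with the D-fructose-derived ketone (Oxone (2KHSO5·KHSO4·K2SO4), K2CO3, MeCN/dimethoxymethane/aqueous buffer, 0 °C), whose known sense for E-trisubstituted alkenes is R,R at both sites, comes back to the route at 25 and makes no further compound (F0).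

Further compounds
F1 | step 14 | 1β-methanesulfonyloxy-8α-triethylsilyloxyeudesm-4-en-12,6α-olide | C[C@H]1[C@@H]2[C@@H](O[Si](CC)(CC)CC)C[C@]3([C@H](OS(C)(=O)=O)CCC(=C3[C@H]2OC1=O)C)C
F2 | step 14 | (1(10)E,4E)-8α-triethylsilyloxygermacra-1(10),4-dien-12,6α-olide (11S) | C[C@H]1[C@@H]2[C@@H](O[Si](CC)(CC)CC)C/C(C)=C/CC/C(C)=C/[C@H]2OC1=O
F3 | step 14 | (1R,10R,4R,5R)-1,10:4,5-diepoxy-8α-triethylsilyloxygermacran-12,6α-olide (11S) | C[C@H]1[C@@H]2[C@@H](O[Si](CC)(CC)CC)C[C@@]3(C)O[C@@H]3CC[C@@]3(C)O[C@@H]3[C@H]2OC1=O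
F4 | step 14 | (1R,10R,4R,5R)-1,10:4,5-diepoxy-8α-triethylsilyloxygermacr-11(13)-en-12,6α-olide | C=C1[C@@H]2[C@@H](O[Si](CC)(CC)CC)C[C@@]3(C)O[C@@H]3CC[C@@]3(C)O[C@@H]3[C@H]2OC1=O
F5 | step 14 | (1R,10R,4R,5R)-1,10:4,5-diepoxy-11-hydroxy-8α-triethylsilyloxy-13-norgermacr-7(11)-en-12,6α-olide | CC[Si](CC)(CC)O[C@H]1C[C@@]2(C)O[C@@H]2CC[C@@]2(C)O[C@@H]2[C@H]2OC(=O)C(O)=C12
F6 | step 14 | 11-O-trifluoromethanesulfonate of F5 | CC[Si](CC)(CC)O[C@H]1C[C@@]2(C)O[C@@H]2CC[C@@]2(C)O[C@@H]2[C@H]2OC(=O)C(OS(=O)(=O)C(F)(F)F)=C12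
F7 | step 14 | (1R,10R,4R,5R)-1,10:4,5-diepoxy-13-hydroxy-8α-triethylsilyloxygermacr-7(11)-en-12,6α-olide | CC[Si](CC)(CC)O[C@H]1C[C@@]2(C)O[C@@H]2CC[C@@]2(C)O[C@@H]2[C@H]2OC(=O)C(CO)=C12
F8 | step 14 | (1R,10R,4R,5R)-13-(tert-butyldimethylsilyloxy)-1,10:4,5-diepoxy-8α-triethylsilyloxygermacr-7(11)-en-12,6α-olide | CC[Si](CC)(CC)O[C@H]1C[C@@]2(C)O[C@@H]2CC[C@@]2(C)O[C@@H]2[C@H]2OC(=O)C(CO[Si](C)(C)C(C)(C)C)=C12
F9 | step 14 | (1R,10R,4R,5R)-13-(tert-butyldimethylsilyloxy)-1,10:4,5-diepoxy-8α-hydroxygermacr-7(11)-en-12,6α-olide | O[C@H]1C[C@@]2(C)O[C@@H]2CC[C@@]2(C)O[C@@H]2[C@H]2OC(=O)C(CO[Si](C)(C)C(C)(C)C)=C12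
F10 | step 11 | 1β-hydroxy-13-oxo-8α-triethylsilyloxyeudesma-4,7(11)-dien-12,6α-olide | CC[Si](CC)(CC)O[C@H]1C[C@@]2(C)[C@H](O)CCC(C)=C2[C@H]2OC(=O)C(C=O)=C12
F0 | step 17 | none | none
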